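The product of a new flask was the business of the meeting: how much forms by 25 min, and of which hand.

common to all: left-handed substrate 20 mM; right-handed substrate 20 mM; free catalyst 40 µM

| flask | reagent | impurity | remark | time |
|---|---|---|---|---|
| Sunday's | 12 mM | 4.6 µM | run made earlier |  |
| Tuesday's | 12 mM | 10 µM | run made earlier |  |
| flask | 12.0 mM | 6.9 µM |  | 25 min |

| run | time / min | left-handed substrate / % | right-handed substrate / % |
|---|---|---|---|
| Sunday's | 2.00 | 43.1 | 49.7 |
| Sunday's | 3.00 | 42.5 | 49.9 |
| Sunday's | 5.00 | 36.7 | 50.0 |
| Sunday's | 8.00 | 36.3 | 49.4 |
| Sunday's | 10.0 | 32.9 | 49.2 |
| Sunday's | 15.0 | 29.8 | 47.8 |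
| Sunday's | 25.0 | 26.2 | 50.1 |
| Tuesday's | 1.33 | 44.7 | 50.8 |
| Tuesday's | 4.00 | 40.5 | 49.9 |
| Tuesday's | 8.00 | 36.3 | 49.1 |
| Tuesday's | 10.0 | 34.2 | 49.3 |
| Tuesday's | 15.0 | 30.4 | 49.1 |
| Tuesday's | 20.0 | 27.6 | 49.6 |
| Tuesday's | 25.0 | 26.5 | 48.4 |

(scatter of a reading: 1 percentage point)

- part of the left-handed substrate and right-handed substrate charged together that has reacted at 25 min
- excess of left-handed product over right-handed product in the product at 25 min
- excess of right-handed substrate over left-handed substrate among what is left of the two at 25 min

- free catalyst is single-handed; left-handed substrate and right-handed substrate are mirror images of each other, charged as a racemate, each of them at the stated concentration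
- an excess is the difference of the two amounts in percent of their sum
- an excess is below zero if the other one leads

The chair noted that the reagent is the limiting reagent, 12.0 mM against 20 mM of left-handed substrate. The kineticist assumed that it is spent in equal amount with the substrate, so that each last reading of left-handed substrate L also gives the unspent reagent B. She defined Θ as the logarithm of L/B divided by the same ratio at the charge. If the rate goes with W·L·B, where W is the working catalyst, taken as free catalyst minus impurity, then at these charges and this time Θ grows in proportion to W.

She read Θ = 0.930 from Sunday's run, with W = 35.4 µM, and Θ = 0.895 from Tuesday's, with W = 30.0 µM. The mean of Θ/W is 28.0 mM⁻¹, which she called s, the progress per working catalyst. She warned that a scatter of 1 percentage point weighs heavily on so small a B, so the two runs do not prove the proportion.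

For the new flask she took W = 33.1 µM, so Θ = 0.928. Solving for the left-handed substrate reacted, and counting it in percent of the two substrates charged together, she committed to 23.8%, a figure that says nothing of the hand of the product.

The forecaster differed slightly, giving 24.7% reacted, with 92% and 30% for the two excesses, on the ground that “The left-handed substrate is consumed selectively, and the right-handed substrate barely moves”.

The flask gave 23.8%, 7.49% and 28.7%.

    reagent + free catalyst + right-handed substrate → free catalyst + right-handed product (k = 160 M⁻² s⁻¹)
    left-handed product ⇌ right-handed product (k = 0.00170 s⁻¹)
    free catalyst + impurity → spent catalyst (k = 3.20 × 10⁵ M⁻¹ s⁻¹)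
    reagent ⇌ dormant form (K = 1.20, k = 0.00510 s⁻¹)
    reagent + free catalyst + left-handed substrate → free catalyst + left-handed product (k = 5000 M⁻² s⁻¹)

The excess in the product parted from the forecast because left-handed product turns into right-handed product, with a forward half-life of 6.8 min, shorter than the 25 min of the run. The same flask run without that step, both ways, gives an excess of 91.9% in the product. That step takes up no substrate, so s, read from substrate readings, speaks to the 23.8% reacted and not to the hand of the product.

In the neighbour flask with 0.010 mM of free catalyst, W is 3.10 µM, and s gives 5.54% reacted. The computed neighbour reached 5.92%.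

Readings and results were generated by integration on assumed constants.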